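Daucane numbering: C1 angular-methyl carbon, C4 isopropyl carbinol, C5 ring-fusion CH, C6–C10 the rest of the seven-membered ring. The route rests on the C5–C6 bond and exploits the 1,3-diol unit O4–C4–C5–C6–O6 on the cyclopentane ring: silicon stands in for O6 and ties C6 to the C4 oxygen of a cyclopentenyl silyl ether. 5-Exo radical closure of this temporary oxasilolane ring forms C5–C6 cis to O4, and the resulting C1 radical is allylated on the opposite face, which sets the quaternary centre and the trans ring fusion in the same operation. Tamao oxidation, alkoxyallylboration (C7, C8), ring-closing metathesis (C8=C9), epoxidation and esterification complete the target.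

Key step: step 5

Assumption: compounds 1, 4, 10, 16, 17 and 26 and the reagents named on the Conditions lines are taken as commercial; α/β refer to the daucane skeleton with the angular methyl on the β face (H5 α, trans-fused).

Step 1
Reactants: 1 3-methylcyclopent-2-en-1-one
Product: 2 (S)-3-methylcyclopent-2-en-1-ol
Conditions: (R)-2-methyl-CBS-oxazaborolidine (10 mol%), BH3·SMe2, THF, −20 °C; MeOH quench
Reagents that add atoms: none
Why: Corey–Bakshi–Shibata reduction should deliver hydride to the carbonyl face chosen by the (R)-oxazaborolidine (alkenyl arm as the large group), setting the (S)-carbinol that later fixes the absolute configuration of C4.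

Step 2
Reactants: 2 (S)-3-methylcyclopent-2-en-1-ol
Product: 3 (S)-3-methylcyclopent-2-en-1-yl N,N-diisopropylcarbamate
Conditions: NaH, THF, 0 °C; iPr2NCOCl, reflux
Reagents that add atoms: N,N-diisopropylcarbamoyl chloride, CC(C)N(C(C)C)C(Cl)=O
Why: O-carbamoylation of the sodium alkoxide should give the carbamate that serves as directing and leaving group for the lithiation–borylation, with no change at the stereocentre.

Step 3
Reactants: 3 (S)-3-methylcyclopent-2-en-1-yl N,N-diisopropylcarbamate; 4 2-isopropyl-4,4,5,5-tetramethyl-1,3,2-dioxaborolane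
Product: 8 (R)-3-methyl-1-(propan-2-yl)cyclopent-2-en-1-ol, via lithiated carbamate 5 (not isolated), via lithium boronate complex 6 (not isolated), via tertiary allylic pinacol boronate 7 (not isolated)
Conditions: sBuLi, TMEDA, Et2O, −78 °C; then 4, −78 °C; MgBr2·OEt2, MeOH, −78 °C to rt; then NaOH, H2O2, THF, 0 °C
Reagents that add atoms: hydrogen peroxide, OO
Why: Carbamate-directed α-lithiation, stereoretentive borylation, anti 1,2-metallate rearrangement and stereoretentive C–B oxidation (lithiation–borylation) should replace the carbinol hydrogen by isopropyl with net retention, giving the tertiary allylic alcohol with C4 (R).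

Step 4
Reactants: 8 (R)-3-methyl-1-(propan-2-yl)cyclopent-2-en-1-ol
Product: 9 (R)-(bromomethyl)dimethyl{[3-methyl-1-(propan-2-yl)cyclopent-2-en-1-yl]oxy}silane
Conditions: BrCH2SiMe2Cl, Et3N, DMAP (cat.), CH2Cl2, 0 °C to rt
Reagents that add atoms: (bromomethyl)chlorodimethylsilane, C[Si](C)(Cl)CBr
Why: Amine/DMAP-mediated O-silylation of the tertiary alcohol should install the bromomethylsilyl tether on the C4 oxygen without touching the stereocentre.

Step 5
Reactants: 9 (R)-(bromomethyl)dimethyl{[3-methyl-1-(propan-2-yl)cyclopent-2-en-1-yl]oxy}silane; 10 allyltributylstannane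
Product: 13 (3aR,4R,6aR)-2,2,4-trimethyl-6a-(propan-2-yl)-4-(prop-2-en-1-yl)hexahydro-2H-cyclopenta[d][1,2]oxasilole, via α-silyl radical 11 (not isolated), via tertiary C1 radical 12 (not isolated)
Conditions: AIBN (0.2 equiv, in portions), 10 (5 equiv), benzene (0.05 M), 80 °C
Reagents that add atoms: none
Why: The tributyltin radical abstracts bromine to give α-silyl radical 11, which attacks C5 of the cyclopentene (forming C5–C6) and leaves tertiary radical 12 at C1, which is quenched by SH2′ allyl transfer from the stannane with release of the chain-carrying tin radical. The closest known reaction types are the silicon-tethered (bromomethyl)silyl ether radical cyclization and the Keck radical allylation, run here as one cyclization–trapping cascade. The one ring that closes is the five-membered oxasilolane, in the 5-exo-trig mode. C5 is controlled by the three-atom O–Si–C tether, which reaches only the alkene face that carries the C4 oxygen (C6 cis to O4), and C1 by approach of the stannane to the convex face anti to the new C5–C6 bond, which puts allyl trans and methyl cis to C6, the trans C1/C5 relation of the hydroazulene. The step needs 5-exo over 6-endo closure (secured because C5 is the unsubstituted alkene carbon and attack there gives a tertiary radical), closure before allylation (the unimolecular cyclization outruns addition of the α-silyl radical to the unactivated stannane) and facial control at C1 (secured by the cup shape of the cis-fused bicycle).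

Step 6
Reactants: 13 (3aR,4R,6aR)-2,2,4-trimethyl-6a-(propan-2-yl)-4-(prop-2-en-1-yl)hexahydro-2H-cyclopenta[d][1,2]oxasilole
Product: 14 (1R,2S,3R)-2-(hydroxymethyl)-3-methyl-1-(propan-2-yl)-3-(prop-2-en-1-yl)cyclopentan-1-ol
Conditions: 30% H2O2, KF, KHCO3, THF/MeOH (1:1), 45 °C
Reagents that add atoms: hydrogen peroxide, OO
Why: Tamao–Fleming oxidation of the cyclic alkoxysilane should replace the C6–Si bond by C6–OH and free the C4 hydroxyl, the monosubstituted alkene being inert to basic peroxide.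

Step 7
Reactants: 14 (1R,2S,3R)-2-(hydroxymethyl)-3-methyl-1-(propan-2-yl)-3-(prop-2-en-1-yl)cyclopentan-1-ol
Product: 15 (1R,2R,5R)-2-hydroxy-5-methyl-2-(propan-2-yl)-5-(prop-2-en-1-yl)cyclopentane-1-carbaldehyde
Conditions: TEMPO (10 mol%), PhI(OAc)2, CH2Cl2, rt
Reagents that add atoms: none
Why: The TEMPO/PhI(OAc)2 oxidation is selective for the primary alcohol and, being non-basic, should give the β-hydroxy aldehyde without retro-aldol cleavage or epimerization at C5.

Step 8
Reactants: 16 4-methoxyphenol; 17 3-chloro-2-methylprop-1-ene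
Product: 18 1-methoxy-4-[(2-methylprop-2-en-1-yl)oxy]benzene
Conditions: K2CO3, DMF, 60 °C
Reagents that add atoms: none
Why: Williamson ether synthesis (SN2 of the phenoxide on the primary allylic chloride) should give the aryl methallyl ether that serves as the γ-alkoxyallyl donor.

Step 9
Reactants: 15 (1R,2R,5R)-2-hydroxy-5-methyl-2-(propan-2-yl)-5-(prop-2-en-1-yl)cyclopentane-1-carbaldehyde; 18 1-methoxy-4-[(2-methylprop-2-en-1-yl)oxy]benzene
Product: 23 (1R,2S,3R)-2-[(1R,2R)-1-hydroxy-2-(4-methoxyphenoxy)-3-methylbut-3-en-1-yl]-3-methyl-1-(propan-2-yl)-3-(prop-2-en-1-yl)cyclopentan-1-ol, via lithiated allyl ether 19 (not isolated), via lithium methoxyborate 20 (not isolated), via γ-aryloxyallylborane 21 (not isolated), via borinate adduct 22 (not isolated)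
Conditions: 18, sBuLi, THF, −78 °C; (−)-Ipc2BOMe, −78 °C; BF3·OEt2, −78 °C; then 15, −78 to −40 °C; NaOH, H2O2, 0 °C to rt
Reagents that add atoms: none
Why: In this Brown alkoxyallylboration the (Z)-γ-aryloxyallylborane should react through a chair-like six-membered transition state to give the syn C6-OH/C7-OAr pair, with the isopinocampheyl groups derived from (+)-α-pinene selecting the aldehyde face that gives (6R,7R).

Step 10
Reactants: 23 (1R,2S,3R)-2-[(1R,2R)-1-hydroxy-2-(4-methoxyphenoxy)-3-methylbut-3-en-1-yl]-3-methyl-1-(propan-2-yl)-3-(prop-2-en-1-yl)cyclopentan-1-ol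
Product: 24 7β-(4-methoxyphenoxy)dauc-8-ene-4β,6α-diol
Conditions: second-generation Grubbs catalyst RuCl2(=CHPh)(H2IMes)(PCy3) (10 mol%), CH2Cl2 (5 mM), 40 °C
Reagents that add atoms: none
Why: Ring-closing metathesis of the monosubstituted and the 1,1-disubstituted alkene should close the seven-membered ring as the trisubstituted C8=C9 alkene with loss of ethene, the trans arms on C1 and C5 being already in place.

Step 11
Reactants: 24 7β-(4-methoxyphenoxy)dauc-8-ene-4β,6α-diol
Product: 25 8α,9α-epoxy-7β-(4-methoxyphenoxy)daucane-4β,6α-diol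
Conditions: mCPBA, NaHCO3, CH2Cl2, 0 °C
Reagents that add atoms: meta-chloroperoxybenzoic acid, OOC(=O)c1cccc(Cl)c1
Why: Prilezhaev epoxidation should take place on the α face of C8=C9, because the β face is screened by the allylic C7 aryloxy group and the angular C1 methyl while the α C6 hydroxyl can guide the peracid by hydrogen bonding.

Step 12
Reactants: 25 8α,9α-epoxy-7β-(4-methoxyphenoxy)daucane-4β,6α-diol; 26 4-acetoxybenzoyl chloride
Product: 27 8α,9α-epoxy-4β-hydroxy-7β-(4-methoxyphenoxy)daucan-6α-yl 4-acetoxybenzoate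
Conditions: pyridine, DMAP (cat.), CH2Cl2, 0 °C to rt
Reagents that add atoms: none
Why: DMAP-catalysed acylation should esterify the only secondary hydroxyl (C6) and leave the hindered tertiary C4 hydroxyl untouched.

Step 13
Reactants: 27 8α,9α-epoxy-4β-hydroxy-7β-(4-methoxyphenoxy)daucan-6α-yl 4-acetoxybenzoate
Product: 28 8α,9α-epoxy-4β,7β-dihydroxydaucan-6α-yl 4-acetoxybenzoate
Conditions: (NH4)2Ce(NO3)6, pyridine, MeCN/H2O (4:1), 0 °C
Reagents that add atoms: none
Why: Oxidative dearylation of the 4-methoxyphenyl ether (single-electron oxidation of the electron-rich ring and hydrolysis to benzoquinone) should release the C7 hydroxyl, with the pyridine buffer shielding the epoxide from acid and the electron-poor benzoate ring staying inert.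

Step 14
Reactants: 28 8α,9α-epoxy-4β,7β-dihydroxydaucan-6α-yl 4-acetoxybenzoate
Product: 29 8α,9α-epoxy-4β,7β-dihydroxydaucan-6α-yl 4-hydroxybenzoate (CNP0290052.1)
Conditions: pyrrolidine, CH2Cl2, 0 °C to rt
Reagents that add atoms: none
Why: Aminolysis of the phenolic acetate should be much faster than attack on the hindered secondary benzoate or the trisubstituted epoxide, giving the free phenol of the target.

Compound list
1 | 3-methylcyclopent-2-en-1-one | CC1=CC(=O)CC1 | starting material
2 | (S)-3-methylcyclopent-2-en-1-ol | O[C@H]1CCC(C)=C1 | intermediate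
3 | (S)-3-methylcyclopent-2-en-1-yl N,N-diisopropylcarbamate | CC(C)N(C(C)C)C(=O)O[C@H]1CCC(C)=C1 | intermediate
4 | 2-isopropyl-4,4,5,5-tetramethyl-1,3,2-dioxaborolane | CC(C)B1OC(C)(C)C(C)(C)O1 | starting material
5 | (S)-1-lithio-3-methylcyclopent-2-en-1-yl N,N-diisopropylcarbamate | CC(C)N(C(C)C)C(=O)O[C@@]1([Li])CCC(C)=C1 | intermediate
6 | lithium boronate complex of 5 and 4 | [Li+].CC(C)N(C(C)C)C(=O)O[C@@]1([B-]2(C(C)C)OC(C)(C)C(C)(C)O2)CCC(C)=C1 | intermediate
7 | (S)-4,4,5,5-tetramethyl-2-[3-methyl-1-(propan-2-yl)cyclopent-2-en-1-yl]-1,3,2-dioxaborolane | CC(C)[C@]1(B2OC(C)(C)C(C)(C)O2)CCC(C)=C1 | intermediate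
8 | (R)-3-methyl-1-(propan-2-yl)cyclopent-2-en-1-ol | CC(C)[C@]1(O)CCC(C)=C1 | intermediate
9 | (R)-(bromomethyl)dimethyl{[3-methyl-1-(propan-2-yl)cyclopent-2-en-1-yl]oxy}silane | CC(C)[C@]1(O[Si](C)(C)CBr)CCC(C)=C1 | intermediate
10 | allyltributylstannane | C=CC[Sn](CCCC)(CCCC)CCCC | starting material
11 | α-silyl radical from 9 | CC(C)[C@]1(O[Si](C)(C)[CH2])CCC(C)=C1 | intermediate
12 | cis-fused oxasilolane with tertiary radical at C1 | CC(C)[C@]12CC[C](C)[C@H]1C[Si](C)(C)O2 | intermediate
13 | (3aR,4R,6aR)-2,2,4-trimethyl-6a-(propan-2-yl)-4-(prop-2-en-1-yl)hexahydro-2H-cyclopenta[d][1,2]oxasilole | CC(C)[C@]12CC[C@](C)(CC=C)[C@H]1C[Si](C)(C)O2 | intermediate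
14 | (1R,2S,3R)-2-(hydroxymethyl)-3-methyl-1-(propan-2-yl)-3-(prop-2-en-1-yl)cyclopentan-1-ol | CC(C)[C@]1(O)CC[C@](C)(CC=C)[C@H]1CO | intermediate
15 | (1R,2R,5R)-2-hydroxy-5-methyl-2-(propan-2-yl)-5-(prop-2-en-1-yl)cyclopentane-1-carbaldehyde | CC(C)[C@]1(O)CC[C@](C)(CC=C)[C@H]1C=O | intermediate
16 | 4-methoxyphenol | COc1ccc(O)cc1 | starting material
17 | 3-chloro-2-methylprop-1-ene | CC(=C)CCl | starting material
18 | 1-methoxy-4-[(2-methylprop-2-en-1-yl)oxy]benzene | COc1ccc(OCC(C)=C)cc1 | intermediate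
19 | [1-(4-methoxyphenoxy)-2-methylprop-2-en-1-yl]lithium | COc1ccc(OC([Li])C(C)=C)cc1 | intermediate
20 | lithium methoxy[(Z)-3-(4-methoxyphenoxy)-2-methylprop-2-en-1-yl]diisopinocampheylborate | [Li+].CO[B-](C/C(C)=C\Oc1ccc(OC)cc1)([C@@H]1C[C@@H]2C[C@H]([C@H]1C)C2(C)C)[C@@H]1C[C@@H]2C[C@H]([C@H]1C)C2(C)C | intermediate
21 | [(Z)-3-(4-methoxyphenoxy)-2-methylprop-2-en-1-yl]diisopinocampheylborane | COc1ccc(O/C=C(C)\CB([C@@H]2C[C@@H]3C[C@H]([C@H]2C)C3(C)C)[C@@H]2C[C@@H]3C[C@H]([C@H]2C)C3(C)C)cc1 | intermediate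
22 | O-diisopinocampheylboryl derivative of 23 at the C6 oxygen | CC(C)[C@]1(O)CC[C@](C)(CC=C)[C@H]1[C@@H](OB([C@@H]2C[C@@H]3C[C@H]([C@H]2C)C3(C)C)[C@@H]2C[C@@H]3C[C@H]([C@H]2C)C3(C)C)[C@H](Oc2ccc(OC)cc2)C(C)=C | intermediate
23 | (1R,2S,3R)-2-[(1R,2R)-1-hydroxy-2-(4-methoxyphenoxy)-3-methylbut-3-en-1-yl]-3-methyl-1-(propan-2-yl)-3-(prop-2-en-1-yl)cyclopentan-1-ol | CC(C)[C@]1(O)CC[C@](C)(CC=C)[C@H]1[C@@H](O)[C@H](Oc1ccc(OC)cc1)C(C)=C | intermediate
24 | 7β-(4-methoxyphenoxy)dauc-8-ene-4β,6α-diol | CC(C)[C@]1(O)CC[C@]2(C)CC=C(C)[C@@H](Oc3ccc(OC)cc3)[C@H](O)[C@H]21 | intermediate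
25 | 8α,9α-epoxy-7β-(4-methoxyphenoxy)daucane-4β,6α-diol | CC(C)[C@]1(O)CC[C@]2(C)C[C@@H]3O[C@]3(C)[C@@H](Oc3ccc(OC)cc3)[C@H](O)[C@H]21 | intermediate
26 | 4-acetoxybenzoyl chloride | CC(=O)Oc1ccc(cc1)C(Cl)=O | starting material
27 | 8α,9α-epoxy-4β-hydroxy-7β-(4-methoxyphenoxy)daucan-6α-yl 4-acetoxybenzoate | CC(C)[C@]1(O)CC[C@]2(C)C[C@@H]3O[C@]3(C)[C@@H](Oc3ccc(OC)cc3)[C@H](OC(=O)c3ccc(OC(C)=O)cc3)[C@H]21 | intermediate
28 | 8α,9α-epoxy-4β,7β-dihydroxydaucan-6α-yl 4-acetoxybenzoate | CC(C)[C@]1(O)CC[C@]2(C)C[C@@H]3O[C@]3(C)[C@@H](O)[C@H](OC(=O)c3ccc(OC(C)=O)cc3)[C@H]21 | intermediate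
29 | 8α,9α-epoxy-4β,7β-dihydroxydaucan-6α-yl 4-hydroxybenzoate (CNP0290052.1) | CC(C)[C@]1(O)CC[C@]2(C)C[C@@H]3O[C@]3(C)[C@@H](O)[C@H](OC(=O)c3ccc(O)cc3)[C@H]21 | target

Total step count: 14 steps.
Longest linear sequence: 13 steps (steps 1 to 7 and 9 to 14; step 8 is a one-step side branch).

Steps most likely to fail

Step 5. Allyl transfer to the hindered tertiary radical may be too slow, so that 1,5-hydrogen shift from the isopropyl group, disproportionation or premature allylation of the α-silyl radical overtake the cascade. Facial selectivity at C1 may also erode. The fallback replaces the tin chain by degenerative xanthate transfer with a sulfone as allyl donor; it sets out from 9 and comes back at 13. Bromide 9 is treated with potassium O-ethyl xanthate in acetone to give the S-(silylmethyl) O-ethyl xanthate F1. F1 is then heated with allyl ethyl sulfone and dilauroyl peroxide in 1,2-dichloroethane. Reversible xanthate transfer stores the radicals, and loss of SO2 from the ethylsulfonyl radical makes the allyl transfer irreversible, which should give 13.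

Step 3. The lithiated cyclic allyl carbamate may lose its configuration, borylation may occur at the γ-carbon, or the 1,2-shift of the bulky isopropyl group may stall. The fallback carries the secondary alcohol through the tethered cascade and brings in isopropyl afterwards; it sets out from 2 and comes back at 14.
- Alcohol 2 is silylated with (bromomethyl)chlorodimethylsilane (Et3N, DMAP) to the (bromomethyl)silyl ether F2.
- The conditions of step 5 should turn F2 into the cis-fused allylated oxasilolane F3.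
- Tamao oxidation (H2O2, KF, KHCO3) gives the diol F4.
- TBSCl/imidazole protects the primary hydroxyl as the silyl ether F5.
- Dess–Martin periodinane oxidizes the secondary alcohol to the cyclopentanone F6.
- Isopropylmagnesium chloride with CeCl3 (THF, −78 °C) should add anti to the C5 side chain to give the tertiary alcohol F7.
- Bu4NF removes the silyl ether to give 14.

Step 9. Addition to the neopentyl-type aldehyde may be slow, which invites borotropic scrambling of the (Z)-allylborane, mismatched double diastereoselection, or retro-aldol and dehydration of the β-hydroxy aldehyde. The fallback is an auxiliary-controlled glycolate aldol; it sets out from 15 and comes back at 23.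
- (4-Methoxyphenoxy)acetic acid is activated with pivaloyl chloride/Et3N and coupled with lithiated (S)-4-benzyloxazolidin-2-one to give the acyl oxazolidinone F8.
- The boron enolate of F8 (Bu2BOTf, iPr2NEt, CH2Cl2, −78 °C) should add to 15 in the Evans syn sense to give the aldol adduct F9.
- Me(MeO)NH·HCl/AlMe3 converts F9 into the Weinreb amide F10.
- MeMgBr gives the methyl ketone F11.
- Wittig methylenation (Ph3P=CH2, THF, −78 to 0 °C) gives 23.

Further compounds
F1 | step 5 | O-ethyl S-{[dimethyl({(R)-3-methyl-1-(propan-2-yl)cyclopent-2-en-1-yl}oxy)silyl]methyl} carbonodithioate | CC(C)[C@]1(O[Si](C)(C)CSC(=S)OCC)CCC(C)=C1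
F2 | step 3 | (S)-(bromomethyl)dimethyl[(3-methylcyclopent-2-en-1-yl)oxy]silane | BrC[Si](C)(C)O[C@H]1CCC(C)=C1
F3 | step 3 | (3aR,4R,6aS)-2,2,4-trimethyl-4-(prop-2-en-1-yl)hexahydro-2H-cyclopenta[d][1,2]oxasilole | C=CC[C@@]1(C)CC[C@@H]2O[Si](C)(C)C[C@H]12
F4 | step 3 | (1S,2S,3R)-2-(hydroxymethyl)-3-methyl-3-(prop-2-en-1-yl)cyclopentan-1-ol | C=CC[C@@]1(C)CC[C@H](O)[C@@H]1CO
F5 | step 3 | (1S,2S,3R)-2-{[(tert-butyldimethylsilyl)oxy]methyl}-3-methyl-3-(prop-2-en-1-yl)cyclopentan-1-ol | C=CC[C@@]1(C)CC[C@H](O)[C@@H]1CO[Si](C)(C)C(C)(C)C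
F6 | step 3 | (2S,3R)-2-{[(tert-butyldimethylsilyl)oxy]methyl}-3-methyl-3-(prop-2-en-1-yl)cyclopentan-1-one | C=CC[C@@]1(C)CCC(=O)[C@@H]1CO[Si](C)(C)C(C)(C)C
F7 | step 3 | (1R,2S,3R)-2-{[(tert-butyldimethylsilyl)oxy]methyl}-3-methyl-1-(propan-2-yl)-3-(prop-2-en-1-yl)cyclopentan-1-ol | C=CC[C@@]1(C)CC[C@@](O)(C(C)C)[C@@H]1CO[Si](C)(C)C(C)(C)C
F8 | step 9 | (S)-4-benzyl-3-[(4-methoxyphenoxy)acetyl]oxazolidin-2-one | COc1ccc(OCC(=O)N2[C@@H](Cc3ccccc3)COC2=O)cc1
F9 | step 9 | (S)-4-benzyl-3-{(2S,3R)-3-hydroxy-3-[(1S,2R,5R)-2-hydroxy-5-methyl-2-(propan-2-yl)-5-(prop-2-en-1-yl)cyclopentyl]-2-(4-methoxyphenoxy)propanoyl}oxazolidin-2-one | CC(C)[C@]1(O)CC[C@](C)(CC=C)[C@H]1[C@@H](O)[C@H](Oc1ccc(OC)cc1)C(=O)N1[C@@H](Cc2ccccc2)COC1=O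
F10 | step 9 | (2S,3R)-3-hydroxy-3-[(1S,2R,5R)-2-hydroxy-5-methyl-2-(propan-2-yl)-5-(prop-2-en-1-yl)cyclopentyl]-N-methoxy-2-(4-methoxyphenoxy)-N-methylpropanamide | CC(C)[C@]1(O)CC[C@](C)(CC=C)[C@H]1[C@@H](O)[C@H](Oc1ccc(OC)cc1)C(=O)N(C)OC
F11 | step 9 | (3S,4R)-4-hydroxy-4-[(1S,2R,5R)-2-hydroxy-5-methyl-2-(propan-2-yl)-5-(prop-2-en-1-yl)cyclopentyl]-3-(4-methoxyphenoxy)butan-2-one | CC(C)[C@]1(O)CC[C@](C)(CC=C)[C@H]1[C@@H](O)[C@H](Oc1ccc(OC)cc1)C(C)=O
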